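The constants used here were set for the occasion; the result is computed.

Theta has a neighbour charged with 8.4 × 10⁻⁴ M of free catalyst, and I want one reckoning that serves that neighbour as well as the flasks below.

| flask | substrate | free catalyst | time | remark | temperature |
|---|---|---|---|---|---|
| theta | 1.1 M | 2.1 mM | 6.0 d | at 20 °C until 30 h, from then on at 60 °C |  |
| delta | 1.1 M | 2.1 mM | 6.0 d |  | 20 °C |
| alpha | 1.1 M | 2.1 mM | 6.0 d |  | 40 °C |
| beta | 1.1 M | 2.1 mM | 6.0 d |  | 60 °C |

    substrate + free catalyst → free catalyst + product (k1 = 0.33 M⁻¹ min⁻¹, Ea1 = 51.0 kJ mol⁻¹)
    2 free catalyst ⇌ resting dimer, settled at all times (K2 = 350 M⁻¹, ΔH2 = 20.0 kJ mol⁻¹)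
    2 free catalyst → spent catalyst A (k3 = 0.026 M⁻¹ min⁻¹, Ea3 = 52.0 kJ mol⁻¹)
    free catalyst → spent catalyst B (k4 = 1.4 × 10⁻⁴ min⁻¹, Ea4 = 108 kJ mol⁻¹)
    (constants at 20 °C)

- a step written with two of one species runs at k times the square of its concentration and takes two of it each time
- the constants hold at 20 °C; other temperatures follow from the activation energies and enthalpies

1. the flask with the highest amount of product, in percent of the substrate charged ("all alike" if they lie within 1.5 percentage points) (theta / delta / alpha / beta / all alike)
2. final product, as a percentage of the substrate charged, in theta
3. final product, as a percentage of the substrate charged, in delta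
4. final product, as a percentage of the substrate charged, in alpha
5. final product, as a percentage of the substrate charged, in beta

Substrate falls at k1 times substrate times free catalyst, so the logarithm of substrate charged over substrate left grows as k1 times the time integral of free catalyst. Spent catalyst B grows as k4 times that same integral. Dividing one by the other cancels the integral, and the resting dimer drops out with it.

I call the result the reach: k1 times the catalyst charged, divided by k4. At the reference temperature it is 4.95. The rule, at one fixed temperature, is that the logarithm equals the reach times the share of charged catalyst that has become spent catalyst B.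

For the share lost I need a catalyst life. The dimer balance at the start leaves 55.2% of the catalyst free, and I hold that share fixed, so the life is one over k4 times that share.

I set the step to spent catalyst A aside. At the start of delta it removes free catalyst at 6.03 × 10⁻⁵ min⁻¹ per unit of free catalyst, slower than the 1.4 × 10⁻⁴ min⁻¹ of the first-order step, but it isn't negligible, so my figures lean high.

My table has one row per temperature:

- Delta, 20 °C: reach 4.95, life 8.99 d.
- Alpha, 40 °C: reach 1.11, life 0.530 d.
- Beta, 60 °C: reach 0.299, life 0.0440 d.

Reading down, the reach shrinks with heat, since k4 has the higher activation energy. In delta the life is longer than the 6.0 d of the run, so the clock stops it. The share lost is 48.7%, the logarithm is 2.41, and I get 91.0%.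

In alpha and beta the life is far shorter than the run, so the reach itself counts, which gives 67.1% and 25.8%.

Theta reads two rows. It still holds 87.0% of its catalyst unspent at 30 h, so it spends 13.0% at delta's reach and the remaining share at beta's reach. The logarithm is 0.903, so I get 59.5%. My winner is delta.

The forecast also names delta, with 90.6% there, 58.7% in theta, 65.3% in alpha and 25.6% in beta. Its grounds are that “the warm flasks kill their catalyst early and stall”. Its alpha stands below mine.

The simulation gives delta, with 90.7% there, 58.7% in theta, 65.4% in alpha and 25.6% in beta. At 6.00 d, delta has 47.9% of its catalyst as spent catalyst B. The reach times that share is 2.37, which leaves 9.34% of the substrate, and the flask holds 9.35%.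

On the neighbour, the reach is 1.98 and the free share at the start is 70.7%. Theta's two-row reckoning then gives a logarithm of 0.423, or 34.5% product. The simulation gives 34.3%.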